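The route rests on cutting the cycloheptane ring into a four-carbon 2-siloxydiene (C8–C11: methylene C8, oxygen-bearing C9, gem-dimethyl C11) and a three-carbon cyclopentenyl carbene (C5–C6–C7, with C5 and C6 the fusion atoms of the five-membered ring). In one rhodium-catalysed operation the carbene cyclopropanates the enol ether and the cis-divinylcyclopropane undergoes Cope rearrangement, which closes the seven-membered ring onto the cyclopentene and sets C5 under catalyst control; C6, C10 and C9 are then relayed from C5. The precursor is a cross-conjugated dienol silyl ether that already carries the finished oxepane–cyclohexane half (built by Shi epoxidation and an epoxide cascade), paired with a cyclopentenyl N-sulfonylhydrazone.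

Key step: step 12

Remarks
- Locants used throughout (not the natural-product numbering): cyclopentene C2(Me)=C3–C4–C5–C6; cycloheptane C5–C6–C7–C8–C9–C10–C11 (C9 carbinol, C11 gem-dimethyl); linker C12–C13; cyclohexane C14–C15–C20–C21–C22–C23 (C15 methyl, C23 carbinol); oxepane C15–C16–C17–C18–C19–O–C20 (C18 hydroxyl, C19 gem-dimethyl). In these locants the target is 5R,6R,9S,10R,14R,15R,18R,20R,23S.
- Assumption: the sense of induction of the chiral dirhodium catalyst in step 12 is not taken for granted; the ligand antipode that delivers the 7R,9S cyclopropane is the one used (both antipodes are available).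
- Compounds 1, 2, 9 and 15, the D-fructose-derived epoxidation ketone and 2-(trifluoromethyl)benzenesulfonohydrazide are taken as purchased.

Step 1
Reactants: 1 (E)-geranyl bromide; 2 N-methoxy-N-methylacetamide
Product: 3 (4E)-N-methoxy-N,5,9-trimethyldeca-4,8-dienamide
Conditions: LiN(iPr)2, THF, −78 °C; then 1, −78 → −20 °C
Reagents that add atoms: none
Why: Alkylation of the lithium enolate of the Weinreb acetamide with the primary allylic bromide (SN2) should give the homologated amide with the E-alkene untouched; no stereocentre is formed.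

Step 2
Reactants: 3 dienyl Weinreb amide
Product: 4 (4R,5R,8R)-4,5:8,9-diepoxy-N-methoxy-N,5,9-trimethyldecanamide
Conditions: D-fructose-derived Shi ketone (0.6 equiv), KHSO5 (Oxone), K2CO3, Bu4NHSO4, Na2B4O7 buffer, MeCN/CH2(OMe)2, 0 °C
Reagents that add atoms: potassium peroxymonosulfate, [K+].[O-]S(=O)(=O)OO
Why: Shi asymmetric epoxidation should epoxidise both electron-rich trisubstituted alkenes through the spiro dioxirane transition state, each under reagent control, giving R at C18 and R,R at C15/C20, while the amide is inert.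

Step 3
Reactants: 4 diepoxy Weinreb amide
Product: 5 (7R,8R,11R)-7,8:11,12-diepoxy-8,12-dimethyltridec-1-en-4-one
Conditions: allylMgBr, THF, −78 °C; pH 7 buffer
Reagents that add atoms: allylmagnesium bromide, C=CC[Mg]Br
Why: Weinreb ketone synthesis: the chelated tetrahedral adduct prevents over-addition and the trisubstituted epoxides are not opened at −78 °C, so the β,γ-unsaturated ketone should result after a neutral quench.

Step 4
Reactants: 5 diepoxy allyl ketone
Product: 6 (3Z,7R,8R,11R)-4-(tert-butyldimethylsilyloxy)-7,8:11,12-diepoxy-8,12-dimethyltrideca-1,3-diene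
Conditions: LiN(iPr)2, THF, −78 °C; TBSCl, HMPA, −78 → 0 °C
Reagents that add atoms: tert-butyldimethylsilyl chloride, CC(C)(C)[Si](C)(C)Cl
Why: Deprotonation occurs at the doubly activated C14 methylene (between carbonyl and vinyl) and O-silylation of the dienolate (silyl enol ether formation) should give the 2-siloxy-1,3-diene, expected mainly as the Z isomer; either geometry serves because C14 is epimerisable after step 5.

Step 5
Reactants: 6 silyl dienol ether
Product: 7 (3R,5aR,6R,9aR)-3-(tert-butyldimethylsilyloxy)-6-ethenyl-2,2,5a-trimethyloctahydro-1-benzoxepin-7(2H)-one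
Conditions: TBSOTf, 2,6-di-tert-butyl-4-methylpyridine, CH2Cl2, −78 °C
Reagents that add atoms: tert-butyldimethylsilyl triflate, CC(C)(C)[Si](C)(C)OS(=O)(=O)C(F)(F)F
Why: Silyl-triflate-promoted epoxide cascade (tandem oxa-/carbacyclisation): the silylated terminal epoxide is opened at C19 by the oxygen of the C15/C20 epoxide, and the epoxonium ion is opened at tertiary C15 with inversion by C14 of the dienol ether through a chair transition state, which should give the trans-fused oxepane–cyclohexanone with C18 and C20 retained from step 2 and the C14 vinyl group equatorial (also the thermodynamic position).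

Step 6
Reactants: 7 bicyclic vinyl ketone
Product: 8 (3R,5aR,6R,7S,9aR)-3-(tert-butyldimethylsilyloxy)-6-ethenyl-2,2,5a,7-tetramethyldecahydro-1-benzoxepin-7-ol
Conditions: MeLi, CeCl3, THF, −78 °C
Reagents that add atoms: methyllithium, [Li]C
Why: 1,2-Addition of the weakly basic organocerium reagent should occur from the equatorial direction, because the axial face is blocked by the axial C15 methyl group, giving the axial C23 hydroxyl and equatorial methyl (23S) without enolising the β,γ-unsaturated ketone.

Step 7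
Reactants: 9 mesityl oxide
Product: 11 3-bromo-4-methylpent-3-en-2-one, via dibromide 10 (not isolated)
Conditions: Br2, CH2Cl2, 0 °C; then Et3N, 0 °C → rt
Reagents that add atoms: bromine, BrBr
Why: Bromine addition to the enone and base-induced loss of HBr from the dibromide (bromination–dehydrobromination) should give the α-bromoenone; no stereocentre remains.

Step 8
Reactants: 8 vinyl carbinol; 11 3-bromo-4-methylpent-3-en-2-one
Product: 13 tetrasubstituted enone (C8–C11 unit joined to the bicycle through C12–C13), via B-alkyl-9-BBN adduct 12 (not isolated)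
Conditions: 9-BBN, THF, 60 °C; then 11, PdCl2(dppf), AsPh3, Cs2CO3, DMF/H2O, 50 °C
Reagents that add atoms: none
Why: Anti-Markovnikov hydroboration of the terminal vinyl group followed by B-alkyl Suzuki–Miyaura coupling with the α-bromoenone should form the C10–C12 bond and deliver the tetrasubstituted enone directly; no stereocentre is formed.

Step 9
Reactants: 13 enone
Product: 14 2-(tert-butyldimethylsilyloxy)diene with both hydroxyls of the bicycle silylated
Conditions: LiN(iPr)2 (2.5 equiv), THF, −78 °C; TBSOTf (2.6 equiv), −78 → 0 °C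
Reagents that add atoms: tert-butyldimethylsilyl triflate, CC(C)(C)[Si](C)(C)OS(=O)(=O)C(F)(F)F
Why: Kinetic deprotonation of the enone at the α′-methyl group (C8) gives the cross-conjugated dienolate, and O-silylation of both the enolate and the C23 lithium alkoxide (silyl enol ether formation and silyl protection) should give the 2-siloxydiene with every hydroxyl masked for the carbene step.

Step 10
Reactants: 15 6-bromo-1,4-dioxaspiro[4.4]non-6-ene
Product: 16 1,4-dioxaspiro[4.4]non-6-ene-6-carbaldehyde
Conditions: n-BuLi, THF, −78 °C; DMF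
Reagents that add atoms: N,N-dimethylformamide, CN(C)C=O
Why: Bromine–lithium exchange and formylation of the vinyllithium with DMF should give the enal with the ketal intact.

Step 11
Reactants: 16 enal
Product: 17 N'-[(E)-1,4-dioxaspiro[4.4]non-6-en-6-ylmethylidene]-2-(trifluoromethyl)benzenesulfonohydrazide
Conditions: 2-(trifluoromethyl)benzenesulfonohydrazide, MgSO4, THF, rt
Reagents that add atoms: 2-(trifluoromethyl)benzenesulfonohydrazide, NNS(=O)(=O)c1ccccc1C(F)(F)F
Why: Condensation of the aldehyde with the sulfonyl hydrazide (hydrazone formation) should give the E N-sulfonylhydrazone, a diazo precursor that decomposes below room temperature.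

Step 12
Reactants: 14 2-siloxydiene; 17 N-sulfonylhydrazone
Product: 20 cyclohepta-1,4-diene cycloadduct (hydroazulene core; C6=C7 and C9(OTBS)=C10; C2 ethylene ketal), via diazoalkane 18 (not isolated), via cis-divinylcyclopropane 19 (not isolated)
Conditions: NaH, Rh2(PTAD)4 (2 mol %; antipode as in the remark), CH2Cl2, −20 °C → rt; then PhMe, 80 °C
Reagents that add atoms: none
Why: Deprotonated 17 loses sulfinate to give vinyldiazomethane 18, which the chiral dirhodium (divalent rhodium) carboxylate converts into a rhodium vinylcarbene that cyclopropanates the electron-rich C8=C9 enol-ether bond of 14 (forming C7–C8 and, transiently, C7–C9) to the cis-divinylcyclopropane 19; its Cope ([3,3]) rearrangement through the boat transition state then breaks C7–C9 and forms C5–C11, giving diene 20. The closest known reaction type is the rhodium-vinylcarbene tandem cyclopropanation/Cope rearrangement with dienes (formal [4+3] cycloaddition), here fed by an N-sulfonylhydrazone as diazo surrogate. The three-membered ring closes by [2+1] carbene addition and the seven-membered ring by the sigmatropic shift, which amounts to a (4+3) annulation onto the C5–C6 edge of the cyclopentene. C5 is the only stereocentre that survives (C7 and C9 become sp2); its configuration is transferred through the boat transition state from the 7R,9S cyclopropane, whose absolute configuration is set by the chiral catalyst. The step needs chemoselectivity for the 1,1-disubstituted silyl enol ether over the tetrasubstituted C10=C11 bond (secured by sterics and electron density) and cis-selectivity in the cyclopropanation (the trans isomer would rearrange only after a stereorandomising homolysis); the boat places only the C5 hydrogen and one C11 methyl inward, which is why gentle heating is planned.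

Step 13
Reactants: 20 cycloadduct
Product: 21 C6,C7-dihydro compound (cis-fused hydroazulene; silyl enol ether retained)
Conditions: H2 (1 atm), Pd/C, EtOAc, rt
Reagents that add atoms: none
Why: Heterogeneous hydrogenation should reduce only the trisubstituted C6=C7 bond (the tetrasubstituted silyl enol ether is too hindered) and deliver hydrogen to the face of C6 opposite the quaternary C11 substituent on C5, which sets the cis ring fusion.

Step 14
Reactants: 21 silyl enol ether
Product: 22 C9 ketone (C10–H as in the target; C2 ketal and both alkyl silyl ethers retained)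
Conditions: Bu4NF, AcOH, THF, −20 °C; then DBU, rt
Reagents that add atoms: none
Why: Fluoride cleaves the silyl enol ether far faster than the alkyl silyl ethers, and base equilibration of the α-centre should place the C10 side chain cis to the C5–C4 bond (both pseudo-equatorial, 1,3 across C11), the thermodynamic and desired configuration.

Step 15
Reactants: 22 C9 ketone
Product: 23 C9 tertiary carbinol (9S)
Conditions: MeMgBr, CeCl3, THF, −78 → 0 °C
Reagents that add atoms: methylmagnesium bromide, C[Mg]Br
Why: Organocerium 1,2-addition to the hindered ketone should occur from the face opposite the adjacent C10 side chain and the five-membered ring (both on the lower face), giving the C9 methyl up and the hydroxyl down (9S).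

Step 16
Reactants: 23 ketal carbinol
Product: 24 C2 ketone
Conditions: PPTS, acetone/H2O, 50 °C
Reagents that add atoms: water, O
Why: Mild acid-catalysed ketal hydrolysis should release the C2 ketone while the silyl ethers and the tertiary alcohol survive, under conditions mild enough to leave the α-stereocentre C6 unchanged.

Step 17
Reactants: 24 C2 ketone
Product: 25 C2=C3 enol triflate
Conditions: KN(SiMe3)2 (2.2 equiv), PhNTf2, THF, −78 °C
Reagents that add atoms: N-phenylbis(trifluoromethanesulfonimide), O=S(=O)(N(c1ccccc1)S(=O)(=O)C(F)(F)F)C(F)(F)F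
Why: Kinetic deprotonation by the bulky amide base removes a C3 methylene proton, not the tertiary C6–H, and O-triflation of the enolate should give the C2=C3 enol triflate regioselectively; the hindered tertiary C9 alkoxide is triflated much more slowly.

Step 18
Reactants: 25 enol triflate
Product: 26 bis(tert-butyldimethylsilyl) ether of the target
Conditions: MeMgBr, Fe(acac)3 (10 mol %), THF/NMP, −20 → 0 °C
Reagents that add atoms: methylmagnesium bromide, C[Mg]Br
Why: Iron-catalysed cross-coupling of the enol triflate with the methyl Grignard reagent (Kumada-type coupling) should install the C2 methyl group with the alkene fixed at C2=C3.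

Step 19
Reactants: 26 bis-silyl ether
Product: 27 target CNP0214586.1
Conditions: Bu4NF, THF, 50 °C
Reagents that add atoms: none
Why: Fluoride-mediated cleavage of both silyl ethers (the tertiary one needs warming) should liberate the triol target without touching the alkene or the tertiary alcohols.

Compound list
1 | (2E)-1-bromo-3,7-dimethylocta-2,6-diene (geranyl bromide) | CC(C)=CCC/C(C)=C/CBr | starting material
2 | N-methoxy-N-methylacetamide | CC(=O)N(C)OC | starting material
3 | (4E)-N-methoxy-N,5,9-trimethyldeca-4,8-dienamide | CC(C)=CCC/C(C)=C/CCC(=O)N(C)OC | intermediate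
4 | (4R,5R,8R)-4,5:8,9-diepoxy-N-methoxy-N,5,9-trimethyldecanamide | CC1(C)O[C@@H]1CC[C@@]2(C)O[C@@H]2CCC(=O)N(C)OC | intermediate
5 | (7R,8R,11R)-7,8:11,12-diepoxy-8,12-dimethyltridec-1-en-4-one | CC1(C)O[C@@H]1CC[C@@]2(C)O[C@@H]2CCC(=O)CC=C | intermediate
6 | (3Z,7R,8R,11R)-4-(tert-butyldimethylsilyloxy)-7,8:11,12-diepoxy-8,12-dimethyltrideca-1,3-diene | CC1(C)O[C@@H]1CC[C@@]2(C)O[C@@H]2CC/C(O[Si](C)(C)C(C)(C)C)=C/C=C | intermediate
7 | (3R,5aR,6R,9aR)-3-(tert-butyldimethylsilyloxy)-6-ethenyl-2,2,5a-trimethyloctahydro-1-benzoxepin-7(2H)-one (trans-fused, vinyl equatorial) | C=C[C@@H]1[C@@]2(C)CC[C@@H](O[Si](C)(C)C(C)(C)C)C(C)(C)O[C@@H]2CCC1=O | intermediate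
8 | (3R,5aR,6R,7S,9aR)-3-(tert-butyldimethylsilyloxy)-6-ethenyl-2,2,5a,7-tetramethyldecahydro-1-benzoxepin-7-ol | C=C[C@@H]1[C@@]2(C)CC[C@@H](O[Si](C)(C)C(C)(C)C)C(C)(C)O[C@@H]2CC[C@]1(C)O | intermediate
9 | 4-methylpent-3-en-2-one (mesityl oxide) | CC(=O)C=C(C)C | starting material
10 | 3,4-dibromo-4-methylpentan-2-one (racemic) | CC(=O)C(Br)C(C)(C)Br | intermediate
11 | 3-bromo-4-methylpent-3-en-2-one | CC(=O)C(Br)=C(C)C | intermediate
12 | 9-{2-[(3R,5aR,6R,7S,9aR)-3-(tert-butyldimethylsilyloxy)-7-hydroxy-2,2,5a,7-tetramethyldecahydro-1-benzoxepin-6-yl]ethyl}-9-borabicyclo[3.3.1]nonane | C(C[C@@H]1[C@@]2(C)CC[C@@H](O[Si](C)(C)C(C)(C)C)C(C)(C)O[C@@H]2CC[C@]1(C)O)B1C2CCCC1CCC2 | intermediate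
13 | 3-{2-[(3R,5aR,6R,7S,9aR)-3-(tert-butyldimethylsilyloxy)-7-hydroxy-2,2,5a,7-tetramethyldecahydro-1-benzoxepin-6-yl]ethyl}-4-methylpent-3-en-2-one | CC(=O)C(CC[C@@H]1[C@@]2(C)CC[C@@H](O[Si](C)(C)C(C)(C)C)C(C)(C)O[C@@H]2CC[C@]1(C)O)=C(C)C | intermediate
14 | 2-(tert-butyldimethylsilyloxy)-3-{2-[(3R,5aR,6R,7S,9aR)-3,7-bis(tert-butyldimethylsilyloxy)-2,2,5a,7-tetramethyldecahydro-1-benzoxepin-6-yl]ethyl}-4-methylpenta-1,3-diene | C=C(O[Si](C)(C)C(C)(C)C)C(CC[C@@H]1[C@@]2(C)CC[C@@H](O[Si](C)(C)C(C)(C)C)C(C)(C)O[C@@H]2CC[C@]1(C)O[Si](C)(C)C(C)(C)C)=C(C)C | intermediate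
15 | 6-bromo-1,4-dioxaspiro[4.4]non-6-ene | BrC1=CCCC12OCCO2 | starting material
16 | 1,4-dioxaspiro[4.4]non-6-ene-6-carbaldehyde | O=CC1=CCCC12OCCO2 | intermediate
17 | N'-[(E)-1,4-dioxaspiro[4.4]non-6-en-6-ylmethylidene]-2-(trifluoromethyl)benzenesulfonohydrazide | FC(F)(F)c1ccccc1S(=O)(=O)N/N=C/C1=CCCC12OCCO2 | intermediate
18 | 6-(diazomethyl)-1,4-dioxaspiro[4.4]non-6-ene | [N-]=[N+]=CC1=CCCC12OCCO2 | intermediate
19 | cis-divinylcyclopropane (7R,9S): C7 carries H and the ketal-bearing cyclopentenyl group, C9 carries OTBS and the C10=C11Me2 alkenyl group cis to it, C8 is CH2 | [C@H]1(C2=CCCC23OCCO3)C[C@@]1(O[Si](C)(C)C(C)(C)C)C(CC[C@@H]4[C@@]5(C)CC[C@@H](O[Si](C)(C)C(C)(C)C)C(C)(C)O[C@@H]5CC[C@]4(C)O[Si](C)(C)C(C)(C)C)=C(C)C | intermediate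
20 | cycloadduct: hydroazulene with C2 ethylene ketal, C6=C7 and C9(OTBS)=C10 double bonds, C5–H as in the target, C11 gem-dimethyl, bis-silylated benzoxepinyl-ethyl chain on C10 | C1(O[Si](C)(C)C(C)(C)C)=C(CC[C@@H]4[C@@]5(C)CC[C@@H](O[Si](C)(C)C(C)(C)C)C(C)(C)O[C@@H]5CC[C@]4(C)O[Si](C)(C)C(C)(C)C)C(C)(C)[C@@H]2CCC3(OCCO3)C2=CC1 | intermediate
21 | C6,C7-dihydro derivative of 20 (H5 and H6 cis) | C1(O[Si](C)(C)C(C)(C)C)=C(CC[C@@H]4[C@@]5(C)CC[C@@H](O[Si](C)(C)C(C)(C)C)C(C)(C)O[C@@H]5CC[C@]4(C)O[Si](C)(C)C(C)(C)C)C(C)(C)[C@@H]2CCC3(OCCO3)[C@@H]2CC1 | intermediate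
22 | C9 ketone (C2 ketal; H5, H6 and H10 all cis) | O=C1[C@H](CC[C@@H]4[C@@]5(C)CC[C@@H](O[Si](C)(C)C(C)(C)C)C(C)(C)O[C@@H]5CC[C@]4(C)O[Si](C)(C)C(C)(C)C)C(C)(C)[C@@H]2CCC3(OCCO3)[C@@H]2CC1 | intermediate
23 | C9 tertiary carbinol (9S; methyl cis to H10, hydroxyl cis to the side chain; C2 ketal) | C[C@@]1(O)[C@H](CC[C@@H]4[C@@]5(C)CC[C@@H](O[Si](C)(C)C(C)(C)C)C(C)(C)O[C@@H]5CC[C@]4(C)O[Si](C)(C)C(C)(C)C)C(C)(C)[C@@H]2CCC3(OCCO3)[C@@H]2CC1 | intermediate
24 | C2 ketone of 23 (cis-fused hydroazulen-2-one) | C[C@@]1(O)[C@H](CC[C@@H]4[C@@]5(C)CC[C@@H](O[Si](C)(C)C(C)(C)C)C(C)(C)O[C@@H]5CC[C@]4(C)O[Si](C)(C)C(C)(C)C)C(C)(C)[C@@H]2CCC(=O)[C@@H]2CC1 | intermediate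
25 | C2=C3 enol triflate | C[C@@]1(O)[C@H](CC[C@@H]4[C@@]5(C)CC[C@@H](O[Si](C)(C)C(C)(C)C)C(C)(C)O[C@@H]5CC[C@]4(C)O[Si](C)(C)C(C)(C)C)C(C)(C)[C@@H]2CC=C(OS(=O)(=O)C(F)(F)F)[C@@H]2CC1 | intermediate
26 | 18,23-bis(tert-butyldimethylsilyl) ether of the target | C[C@@]1(O)[C@H](CC[C@@H]4[C@@]5(C)CC[C@@H](O[Si](C)(C)C(C)(C)C)C(C)(C)O[C@@H]5CC[C@]4(C)O[Si](C)(C)C(C)(C)C)C(C)(C)[C@@H]2CC=C(C)[C@@H]2CC1 | intermediate
27 | CNP0214586.1 (5R,6R,9S,10R,14R,15R,18R,20R,23S) | CC1=CC[C@@H]2[C@H]1CC[C@](C)(O)[C@H](CC[C@@H]1[C@@]3(C)CC[C@@H](O)C(C)(C)O[C@@H]3CC[C@]1(C)O)C2(C)C | target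

Total step count: 19. Longest linear sequence: 16 steps (steps 1–6, 8, 9, 12–19).

Steps most likely to fail

1. Step 12. The non-stabilised vinyl diazo species may cyclise to a pyrazole or dimerise before carbene transfer. The cyclopropanation may also give the trans cyclopropane, or proceed with poor catalyst-controlled face selectivity, so that C5 forms as a mixture. The fallback sets out from 14 and 15 and returns at 22; it uses a donor/acceptor vinyldiazoacetate, for which enantioselective tandem cyclopropanation/Cope reactions with 2-siloxydienes are well established. Bromide 15 is coupled with the Reformatsky reagent BrZnCH2CO2Me (Pd(dba)2, P(t-Bu)3) to give methyl 2-(1,4-dioxaspiro[4.4]non-6-en-6-yl)acetate F1. Diazo transfer (4-acetamidobenzenesulfonyl azide, DBU) gives methyl 2-diazo-2-(1,4-dioxaspiro[4.4]non-6-en-6-yl)acetate F2. With 14 and Rh2(S-DOSP)4 (or its antipode, whichever delivers the required C5 configuration) this should give the C7-methoxycarbonyl cycloadduct F3. Conjugate reduction (Mg, MeOH) gives the saturated ester F4. LiOH and then buffered Bu4NF give the C7 keto acid F5. Photoredox hydrodecarboxylation (acridinium photocatalyst, PhSSPh, visible light) then gives ketone 22.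

2. Step 5. The cascade may terminate through the terminal carbon or the oxygen of the dienol ether, an epoxide may rearrange under the Lewis acid before ring closure, and the β,γ-unsaturated ketone may drift into conjugation. The fallback sets out from 4 and returns at 7; it uses a β-keto ester, the classical terminating nucleophile of epoxy-polyene cyclisations. Acylation of the lithium enolate of methyl acetate with amide 4 gives methyl (6R,7R,10R)-6,7:10,11-diepoxy-7,11-dimethyl-3-oxododecanoate F6. The same silyl triflate conditions (the enol is the nucleophile) should give the bicyclic β-keto ester F7 with the ester equatorial on C14. LiAlH4 gives the diol F8. Selective oxidation of the primary alcohol (TEMPO, PhI(OAc)2) gives the hydroxy aldehyde F9. Wittig methylenation (Ph3P=CH2) gives the secondary vinyl carbinol F10, and Dess–Martin oxidation returns ketone 7.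

3. Step 15. Addition to the hindered cycloheptanone may occur with poor or opposite facial selectivity, or enolisation may compete. The fallback sets out from 22 and returns at 23. Methylenation (Ph3P=CH2 or Cp2TiMe2) gives the C9 exocyclic alkene F11. Epoxidation with dimethyldioxirane from the more accessible lower face gives the spiro-epoxide F12; this places oxygen, not carbon, on the face that a nucleophile prefers, so the facial bias now leads to the desired epimer. Opening of the epoxide at its CH2 carbon with LiBHEt3 gives 23.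

Further compounds
F1 | step 12 | methyl 2-(1,4-dioxaspiro[4.4]non-6-en-6-yl)acetate | COC(=O)CC1=CCCC12OCCO2
F2 | step 12 | methyl 2-diazo-2-(1,4-dioxaspiro[4.4]non-6-en-6-yl)acetate | COC(=O)C(=[N+]=[N-])C1=CCCC12OCCO2
F3 | step 12 | C7-methoxycarbonyl analogue of cycloadduct 20 | C1(O[Si](C)(C)C(C)(C)C)=C(CC[C@@H]4[C@@]5(C)CC[C@@H](O[Si](C)(C)C(C)(C)C)C(C)(C)O[C@@H]5CC[C@]4(C)O[Si](C)(C)C(C)(C)C)C(C)(C)[C@@H]2CCC3(OCCO3)C2=C(C(=O)OC)C1
F4 | step 12 | C7-methoxycarbonyl analogue of 21 (C7 epimers) | C1(O[Si](C)(C)C(C)(C)C)=C(CC[C@@H]4[C@@]5(C)CC[C@@H](O[Si](C)(C)C(C)(C)C)C(C)(C)O[C@@H]5CC[C@]4(C)O[Si](C)(C)C(C)(C)C)C(C)(C)[C@@H]2CCC3(OCCO3)[C@@H]2C(C(=O)OC)C1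
F5 | step 12 | C7-carboxylic acid of ketone 22 (C7 epimers) | O=C1[C@H](CC[C@@H]4[C@@]5(C)CC[C@@H](O[Si](C)(C)C(C)(C)C)C(C)(C)O[C@@H]5CC[C@]4(C)O[Si](C)(C)C(C)(C)C)C(C)(C)[C@@H]2CCC3(OCCO3)[C@@H]2C(C(=O)O)C1
F6 | step 5 | methyl (6R,7R,10R)-6,7:10,11-diepoxy-7,11-dimethyl-3-oxododecanoate | CC1(C)O[C@@H]1CC[C@@]2(C)O[C@@H]2CCC(=O)CC(=O)OC
F7 | step 5 | methyl 3-(tert-butyldimethylsilyloxy)-2,2,5a-trimethyl-7-oxodecahydro-1-benzoxepine-6-carboxylate (ring stereocentres as in 7, ester equatorial) | COC(=O)[C@@H]1[C@@]2(C)CC[C@@H](O[Si](C)(C)C(C)(C)C)C(C)(C)O[C@@H]2CCC1=O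
F8 | step 5 | 6-(hydroxymethyl)-3-(tert-butyldimethylsilyloxy)-2,2,5a-trimethyldecahydro-1-benzoxepin-7-ol (C7 epimers) | OC[C@@H]1[C@@]2(C)CC[C@@H](O[Si](C)(C)C(C)(C)C)C(C)(C)O[C@@H]2CCC1O
F9 | step 5 | 3-(tert-butyldimethylsilyloxy)-7-hydroxy-2,2,5a-trimethyldecahydro-1-benzoxepine-6-carbaldehyde (C7 epimers) | O=C[C@@H]1[C@@]2(C)CC[C@@H](O[Si](C)(C)C(C)(C)C)C(C)(C)O[C@@H]2CCC1O
F10 | step 5 | 3-(tert-butyldimethylsilyloxy)-6-ethenyl-2,2,5a-trimethyldecahydro-1-benzoxepin-7-ol (C7 epimers) | C=C[C@@H]1[C@@]2(C)CC[C@@H](O[Si](C)(C)C(C)(C)C)C(C)(C)O[C@@H]2CCC1O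
F11 | step 15 | C9 exocyclic methylene analogue of ketone 22 | C=C1[C@H](CC[C@@H]4[C@@]5(C)CC[C@@H](O[Si](C)(C)C(C)(C)C)C(C)(C)O[C@@H]5CC[C@]4(C)O[Si](C)(C)C(C)(C)C)C(C)(C)[C@@H]2CCC3(OCCO3)[C@@H]2CC1
F12 | step 15 | C9 spiro-epoxide (oxygen on the lower face, CH2 on the upper face) | C1O[C@@]12[C@H](CC[C@@H]5[C@@]6(C)CC[C@@H](O[Si](C)(C)C(C)(C)C)C(C)(C)O[C@@H]6CC[C@]5(C)O[Si](C)(C)C(C)(C)C)C(C)(C)[C@@H]3CCC4(OCCO4)[C@@H]3CC2
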